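**Strategy.** Everything rests on cutting the trans-fused hydroazulene back to its cyclopentane. The two adjacent ring-fusion carbons, C3a (CH) and C8a (C–CH3), carry the two arms of the seven-membered ring on opposite faces, flanked by C1 (acetoxy) and C3 (carbinol). One operation therefore joins three pieces: a lithiated methallyl dithiane adds to C3a of an (R)-4-silyloxy-2-methylcyclopentenone anti to the silyl ether, and the tetrasubstituted enolate is captured at C8a by acrolein anti to the new arm, forming the C3a–C4 and C8a–C8 bonds and three stereocentres. Ring-closing metathesis later makes the C6=C7 bond, and the C3 tertiary hydroxyl directs both ketone reductions.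

Key step: step 4

Remarks on the chemistry:
- Locants follow the octahydroazulene numbering of the target: C1 (OAc), C2, C3 (C(OH)iPr), C3a (H), C4 (OAng), C5, C6 (CH3, C6=C7), C7, C8 (OBz), C8a (CH3). In all bicyclic compounds the 3a-H is trans and the C8 benzoate cis to the 8a-methyl, as in the target.
- Configuration check: (R) at the silyloxy carbon of 3 leads by anti,anti induction to the ring-fusion configuration of the target, and the chair aldol transition state gives the (S) carbinol needed at C8, so that hydroxyl is benzoylated directly.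
- In the target the C1 and C4 acyloxy groups are both anti to the C3 tertiary hydroxyl. Both ketones are therefore reduced by hydride delivered from that hydroxyl, which requires the isopropyl carbinol to be in place first and C1 to be masked while C3 is a ketone.
- Assumption: the C1 alcohol made in step 7 is drawn as the epimer expected from hydride attack anti to the 8a-methyl; its configuration is erased in step 13 and either epimer serves.

**Route**

Step 1
Reactants: 1 (R)-4-(tert-butyldimethylsilyloxy)cyclopent-2-en-1-one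
Product: 2 (R)-4-(tert-butyldimethylsilyloxy)-2-iodocyclopent-2-en-1-one
Conditions: I2, pyridine/CH2Cl2, 0 °C to rt
Reagents that add atoms: iodine, II
Why: α-Iodination of the enone by the pyridine-mediated addition–iodination–elimination sequence (Johnson iodination) touches only C2, so the silyloxy stereocentre is kept.

Step 2
Reactants: 2 (R)-4-(tert-butyldimethylsilyloxy)-2-iodocyclopent-2-en-1-one
Product: 3 (R)-4-(tert-butyldimethylsilyloxy)-2-methylcyclopent-2-en-1-one
Conditions: Me4Sn, Pd2(dba)3 (cat.), AsPh3, CuI, NMP, 80 °C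
Reagents that add atoms: tetramethylstannane, C[Sn](C)(C)C
Why: Stille cross-coupling of the vinyl iodide with tetramethyltin under neutral Pd/AsPh3/CuI conditions replaces iodine by methyl without exposing the base-sensitive γ-silyloxy enone to base.

Step 3
Reactants: 4 1,3-dithiane; 5 3-chloro-2-methylprop-1-ene
Product: 7 2-(2-methylprop-2-en-1-yl)-1,3-dithiane, via 2-lithio-1,3-dithiane 6 (not isolated)
Conditions: n-BuLi, THF, −30 °C; then 5, −78 °C to rt
Reagents that add atoms: none
Why: Corey–Seebach alkylation, in which the sulfur-stabilised 2-lithio-1,3-dithiane displaces the reactive allylic chloride by SN2.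

Step 4
Reactants: 7 2-(2-methylprop-2-en-1-yl)-1,3-dithiane; 3 (R)-4-(tert-butyldimethylsilyloxy)-2-methylcyclopent-2-en-1-one; 8 acrolein
Product: 12 (2S,3R,4R)-4-(tert-butyldimethylsilyloxy)-2-[(1S)-1-hydroxyprop-2-en-1-yl]-2-methyl-3-[2-(2-methylprop-2-en-1-yl)-1,3-dithian-2-yl]cyclopentan-1-one, via lithiated dithiane 9 (not isolated), via lithium enolate 10 (not isolated), via chlorozinc enolate 11 (not isolated)
Conditions: 7, t-BuLi, THF/HMPA, −78 °C; 3, −78 °C; ZnCl2, THF; 8, −78 °C; aq. NH4Cl
Reagents that add atoms: none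
Why: The sulfur-stabilised carbanion 9, kept as a solvent-separated ion pair by HMPA, adds in the 1,4 sense to the β-carbon of enone 3 on the face opposite the bulky silyloxy group and gives the regiodefined tetrasubstituted lithium enolate 10; exchange to zinc (11) allows a closed six-membered (Zimmerman–Traxler) aldol with acrolein on the face opposite the new dithianyl arm. The closest known reaction type is the three-component coupling of 4-silyloxycyclopentenones (conjugate addition followed by aldol capture of the enolate), combined with the HMPA-directed conjugate addition of 2-lithio-1,3-dithianes. No ring is closed in this step; two C–C bonds form, the future C3a–C4 and C8a–C8 bonds. The ring-fusion CH is set by the silyloxy stereocentre (anti), the quaternary C–CH3 by the adjacent dithianyl arm (anti), and the carbinol by the chair transition state, in which the ring-locked enolate geometry and an equatorial vinyl group should give the (S) alcohol. The step needs 1,4- over 1,2-addition (HMPA and the soft thioacetal anion), addition to the carbonyl of acrolein and not to its alkene (zinc chelate at −78 °C), and no proton transfer within the enolate, which would expel silyloxide (secured by the low temperature).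

Step 5
Reactants: 12 aldol adduct (2S,3R,4R,1'S)
Product: 13 (2S,3R,4R)-2-[(1S)-1-(benzoyloxy)prop-2-en-1-yl]-4-(tert-butyldimethylsilyloxy)-2-methyl-3-[2-(2-methylprop-2-en-1-yl)-1,3-dithian-2-yl]cyclopentan-1-one
Conditions: BzCl, pyridine, DMAP (cat.), CH2Cl2, 0 °C to rt
Reagents that add atoms: benzoyl chloride, O=C(Cl)c1ccccc1
Why: DMAP-catalysed O-acylation of the secondary allylic alcohol is mild enough that neither retro-aldol cleavage nor β-elimination of the silyloxy group is expected, and the carbinol configuration is untouched.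

Step 6
Reactants: 13 benzoate diene
Product: 14 8-(benzoyloxy)-3-(tert-butyldimethylsilyloxy)-6,8a-dimethyl-4,4-(propane-1,3-diyldithio)-3,3a,4,5,8,8a-hexahydroazulen-1(2H)-one (trans-fused; 3-O trans and 8-O cis to the 8a-methyl)
Conditions: Grubbs II (10 mol %), toluene (5 mM, degassed), 80 °C
Reagents that add atoms: none
Why: Ring-closing olefin metathesis between the vinyl and the 1,1-disubstituted methallyl group, helped by the fully substituted carbons at both ends of the tether and by the trans arrangement of the arms, closes the cycloheptene with the trisubstituted C6=C7 bond; thioacetal sulfur binds the NHC–ruthenium carbene only weakly.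

Step 7
Reactants: 14 bicyclic C1 ketone
Product: 15 8-(benzoyloxy)-3-(tert-butyldimethylsilyloxy)-6,8a-dimethyl-4,4-(propane-1,3-diyldithio)-1,2,3,3a,4,5,8,8a-octahydroazulen-1-ol (1-OH cis to the 8a-methyl)
Conditions: NaBH4, CeCl3·7H2O, MeOH/THF, −40 to 0 °C
Reagents that add atoms: none
Why: Luche-type borohydride reduction of the cyclopentanone, where hydride attack anti to the angular 8a-methyl should give mainly the alcohol cis to that methyl; the cerium salt keeps the medium non-basic so the neighbouring benzoate does not migrate, and this stereocentre is erased again in step 13.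

Step 8
Reactants: 15 C1 alcohol
Product: 16 1-O-triisopropylsilyl ether of 15 (3-OTBS and 8-OBz unchanged)
Conditions: TIPSOTf, 2,6-lutidine, CH2Cl2, 0 °C to rt
Reagents that add atoms: triisopropylsilyl trifluoromethanesulfonate, CC(C)[Si](OS(=O)(=O)C(F)(F)F)(C(C)C)C(C)C
Why: Silylation with the silyl triflate and 2,6-lutidine caps even this neopentyl alcohol and gives an ether that outlasts removal of the TBS group and the organometallic step.

Step 9
Reactants: 16 bis-silyl ether
Product: 17 8-(benzoyloxy)-6,8a-dimethyl-4,4-(propane-1,3-diyldithio)-1-(triisopropylsilyloxy)-1,2,3,3a,4,5,8,8a-octahydroazulen-3-ol (3-OH trans to the 8a-methyl)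
Conditions: HF·pyridine, pyridine, THF, 0 °C to rt
Reagents that add atoms: none
Why: Fluoride-mediated desilylation under HF·pyridine cleaves the ordinary secondary TBS ether much faster than the hindered TIPS ether, while esters and the dithiane are inert.

Step 10
Reactants: 17 C3 alcohol
Product: 18 8-(benzoyloxy)-6,8a-dimethyl-4,4-(propane-1,3-diyldithio)-1-(triisopropylsilyloxy)-1,3a,4,5,8,8a-hexahydroazulen-3(2H)-one
Conditions: Dess–Martin periodinane, NaHCO3, CH2Cl2 (dry), 0 °C to rt
Reagents that add atoms: none
Why: Dess–Martin oxidation under buffered, base-free conditions gives the C3 ketone without epimerising the adjacent ring-fusion CH or eliminating the β-silyloxy group, and the dithiane tolerates the anhydrous periodinane.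

Step 11
Reactants: 18 C3 ketone
Product: 19 8-(benzoyloxy)-6,8a-dimethyl-3-(propan-2-yl)-4,4-(propane-1,3-diyldithio)-1-(triisopropylsilyloxy)-1,2,3,3a,4,5,8,8a-octahydroazulen-3-ol (3-OH cis to the 8a-methyl)
Conditions: i-PrMgCl, CeCl3 (anhydrous), THF, −78 °C
Reagents that add atoms: isopropylmagnesium chloride, CC(C)[Mg]Cl
Why: Organocerium (Imamoto) 1,2-addition, nucleophilic but barely basic, should add isopropyl to the enolisable β-silyloxy ketone at −78 °C faster than to the hindered benzoate; attack from the face of the ring-fusion hydrogen (the other face is blocked by the 8a-methyl, the axial dithiane sulfur and the C1 silyloxy group) sets the tertiary hydroxyl cis to the 8a-methyl.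

Step 12
Reactants: 19 tertiary alcohol TIPS ether
Product: 20 8-(benzoyloxy)-6,8a-dimethyl-3-(propan-2-yl)-4,4-(propane-1,3-diyldithio)-1,2,3,3a,4,5,8,8a-octahydroazulene-1,3-diol (both OH cis to the 8a-methyl)
Conditions: TBAF, AcOH (1:1), THF, rt to 45 °C
Reagents that add atoms: none
Why: Fluoride desilylation with acetic acid-buffered TBAF frees the C1 hydroxyl without generating a basic alkoxide next to the benzoate.

Step 13
Reactants: 20 diol
Product: 21 8-(benzoyloxy)-3-hydroxy-6,8a-dimethyl-3-(propan-2-yl)-4,4-(propane-1,3-diyldithio)-3,3a,4,5,8,8a-hexahydroazulen-1(2H)-one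
Conditions: Dess–Martin periodinane, NaHCO3, CH2Cl2 (dry), 0 °C to rt
Reagents that add atoms: none
Why: Dess–Martin oxidation converts the secondary C1 alcohol into the ketone while the tertiary alcohol cannot be oxidised.

Step 14
Reactants: 21 β-hydroxy ketone
Product: 22 8-(benzoyloxy)-6,8a-dimethyl-3-(propan-2-yl)-4,4-(propane-1,3-diyldithio)-1,2,3,3a,4,5,8,8a-octahydroazulene-1,3-diol (1-OH trans and 3-OH cis to the 8a-methyl)
Conditions: Me4NBH(OAc)3, MeCN/AcOH, −20 °C to rt
Reagents that add atoms: none
Why: Evans–Saksena hydroxyl-directed reduction, in which the C3 tertiary hydroxyl binds the triacetoxyborohydride and delivers hydride intramolecularly to the face of C1 that it occupies, should give the 1,3-anti diol with the new C1 hydroxyl trans to the 8a-methyl as the target requires; ketones without a neighbouring hydroxyl are not reduced by this reagent.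

Step 15
Reactants: 22 anti diol
Product: 23 1-O-acetate of 22 (tertiary 3-OH free)
Conditions: Ac2O, pyridine, DMAP (cat.), CH2Cl2, 0 °C to rt
Reagents that add atoms: acetic anhydride, CC(=O)OC(C)=O
Why: DMAP-catalysed acetylation selects the secondary C1 hydroxyl, the hindered tertiary hydroxyl being inert under these conditions.

Step 16
Reactants: 23 acetate dithiane
Product: 24 1-acetoxy-8-(benzoyloxy)-3-hydroxy-6,8a-dimethyl-3-(propan-2-yl)-1,2,3,3a,8,8a-hexahydroazulen-4(5H)-one
Conditions: PhI(O2CCF3)2, NaHCO3, MeCN/H2O (9:1), 0 °C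
Reagents that add atoms: water, O
Why: Oxidative dethioketalisation with the hypervalent iodine reagent (Stork–Zhao conditions) unmasks the C4 ketone within minutes at 0 °C in buffered medium, so the β,γ-alkene should not move into conjugation and the α ring-fusion CH should not epimerise.

Step 17
Reactants: 24 C4 ketone
Product: 25 1-acetoxy-8-(benzoyloxy)-6,8a-dimethyl-3-(propan-2-yl)-1,2,3,3a,4,5,8,8a-octahydroazulene-3,4-diol (4-OH trans and 3-OH cis to the 8a-methyl)
Conditions: Me4NBH(OAc)3, MeCN/AcOH, −30 to −10 °C
Reagents that add atoms: none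
Why: A second Evans–Saksena directed reduction, with the same C3 tertiary hydroxyl delivering hydride to the axial face of C4 (the face syn to the 8a-methyl), should give the equatorial C4 alcohol trans to the 8a-methyl and anti to the tertiary hydroxyl.

Step 18
Reactants: 25 C4 alcohol
Product: 26 (1S,3R,3aS,4S,8S,8aR)-1-acetoxy-8-(benzoyloxy)-3-hydroxy-6,8a-dimethyl-3-(propan-2-yl)-1,2,3,3a,4,5,8,8a-octahydroazulen-4-yl (2Z)-2-methylbut-2-enoate (CNP0248576.1)
Conditions: angelic acid, 2,4,6-trichlorobenzoyl chloride, Et3N, toluene, rt; then 25, 80 °C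
Reagents that add atoms: angelic acid, C/C=C(/C)C(=O)O
Why: Yamaguchi esterification through the mixed anhydride of angelic acid, run without a nucleophilic catalyst so that the Z-alkene does not isomerise to the tiglate, acylates the only free secondary hydroxyl and leaves the tertiary one untouched.

**Compound list**

1 | (R)-4-(tert-butyldimethylsilyloxy)cyclopent-2-en-1-one | O=C1C=C[C@H](O[Si](C)(C)C(C)(C)C)C1 | starting material
2 | (R)-4-(tert-butyldimethylsilyloxy)-2-iodocyclopent-2-en-1-one | O=C1C(I)=C[C@H](O[Si](C)(C)C(C)(C)C)C1 | intermediate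
3 | (R)-4-(tert-butyldimethylsilyloxy)-2-methylcyclopent-2-en-1-one | CC1=C[C@H](O[Si](C)(C)C(C)(C)C)CC1=O | intermediate
4 | 1,3-dithiane | C1CSCSC1 | starting material
5 | 3-chloro-2-methylprop-1-ene | C=C(C)CCl | starting material
6 | 2-lithio-1,3-dithiane | [Li]C1SCCCS1 | intermediate
7 | 2-(2-methylprop-2-en-1-yl)-1,3-dithiane | C=C(C)CC1SCCCS1 | intermediate
8 | acrolein | C=CC=O | starting material
9 | 2-lithio-2-(2-methylprop-2-en-1-yl)-1,3-dithiane | [Li]C1(CC(C)=C)SCCCS1 | intermediate
10 | lithium enolate of the conjugate adduct (dithianyl trans to OTBS) | CC1=C(O[Li])C[C@@H](O[Si](C)(C)C(C)(C)C)[C@@H]1C2(CC(C)=C)SCCCS2 | intermediate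
11 | chlorozinc enolate of the conjugate adduct | CC1=C(O[Zn]Cl)C[C@@H](O[Si](C)(C)C(C)(C)C)[C@@H]1C2(CC(C)=C)SCCCS2 | intermediate
12 | (2S,3R,4R)-4-(tert-butyldimethylsilyloxy)-2-[(1S)-1-hydroxyprop-2-en-1-yl]-2-methyl-3-[2-(2-methylprop-2-en-1-yl)-1,3-dithian-2-yl]cyclopentan-1-one | C=C[C@H](O)[C@@]1(C)C(=O)C[C@@H](O[Si](C)(C)C(C)(C)C)[C@@H]1C2(CC(C)=C)SCCCS2 | intermediate
13 | benzoate of 12 | C=C[C@H](OC(=O)c3ccccc3)[C@@]1(C)C(=O)C[C@@H](O[Si](C)(C)C(C)(C)C)[C@@H]1C2(CC(C)=C)SCCCS2 | intermediate
14 | trans-fused bicyclic C1 ketone (C4 dithiane, 3-OTBS, 8-OBz) | S1CCCSC13CC(C)=C[C@H](OC(=O)c4ccccc4)[C@@]2(C)C(=O)C[C@@H](O[Si](C)(C)C(C)(C)C)[C@H]32 | intermediate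
15 | C1 alcohol (1-OH cis to 8a-methyl) | S1CCCSC13CC(C)=C[C@H](OC(=O)c4ccccc4)[C@@]2(C)[C@H](O)C[C@@H](O[Si](C)(C)C(C)(C)C)[C@H]32 | intermediate
16 | 1-OTIPS, 3-OTBS bis-silyl ether | S1CCCSC13CC(C)=C[C@H](OC(=O)c4ccccc4)[C@@]2(C)[C@H](O[Si](C(C)C)(C(C)C)C(C)C)C[C@@H](O[Si](C)(C)C(C)(C)C)[C@H]32 | intermediate
17 | C3 secondary alcohol, 1-OTIPS | S1CCCSC13CC(C)=C[C@H](OC(=O)c4ccccc4)[C@@]2(C)[C@H](O[Si](C(C)C)(C(C)C)C(C)C)C[C@@H](O)[C@H]32 | intermediate
18 | C3 ketone, 1-OTIPS | S1CCCSC13CC(C)=C[C@H](OC(=O)c4ccccc4)[C@@]2(C)[C@H](O[Si](C(C)C)(C(C)C)C(C)C)CC(=O)[C@H]32 | intermediate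
19 | C3 isopropyl tertiary alcohol, 1-OTIPS | S1CCCSC13CC(C)=C[C@H](OC(=O)c4ccccc4)[C@@]2(C)[C@H](O[Si](C(C)C)(C(C)C)C(C)C)C[C@@](O)(C(C)C)[C@H]32 | intermediate
20 | 1,3-diol (both OH cis to 8a-methyl) | S1CCCSC13CC(C)=C[C@H](OC(=O)c4ccccc4)[C@@]2(C)[C@H](O)C[C@@](O)(C(C)C)[C@H]32 | intermediate
21 | C1 ketone with C3 tertiary alcohol | S1CCCSC13CC(C)=C[C@H](OC(=O)c4ccccc4)[C@@]2(C)C(=O)C[C@@](O)(C(C)C)[C@H]32 | intermediate
22 | 1,3-anti diol (1-OH trans to 8a-methyl) | S1CCCSC13CC(C)=C[C@H](OC(=O)c4ccccc4)[C@@]2(C)[C@@H](O)C[C@@](O)(C(C)C)[C@H]32 | intermediate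
23 | C1 acetate, C4 dithiane | S1CCCSC13CC(C)=C[C@H](OC(=O)c4ccccc4)[C@@]2(C)[C@@H](OC(C)=O)C[C@@](O)(C(C)C)[C@H]32 | intermediate
24 | C4 ketone | O=C1CC(C)=C[C@H](OC(=O)c2ccccc2)[C@@]2(C)[C@@H](OC(C)=O)C[C@@](O)(C(C)C)[C@H]12 | intermediate
25 | C4 alcohol (4-OH trans to 8a-methyl) | O[C@H]1CC(C)=C[C@H](OC(=O)c2ccccc2)[C@@]2(C)[C@@H](OC(C)=O)C[C@@](O)(C(C)C)[C@H]12 | intermediate
26 | (1S,3R,3aS,4S,8S,8aR)-1-acetoxy-8-(benzoyloxy)-3-hydroxy-6,8a-dimethyl-3-(propan-2-yl)-1,2,3,3a,4,5,8,8a-octahydroazulen-4-yl (2Z)-2-methylbut-2-enoate | C/C=C(/C)C(=O)O[C@H]1CC(C)=C[C@H](OC(=O)c2ccccc2)[C@@]2(C)[C@@H](OC(C)=O)C[C@@](O)(C(C)C)[C@H]12 | target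

**Step count and risks**

Total step count: 18. Longest linear sequence: 17 steps (steps 1, 2 and 4 to 18, from 1 to 26).

Steps most likely to fail:

1. Step 4. The dithiane anion may add 1,2 to the α-methyl enone, and the aldol on the hindered tetrasubstituted enolate may reverse or lose facial control while HMPA is present. The fallback sets out from enolate 10, which is quenched at −78 °C with Me3SiCl/Et3N to give the trimethylsilyl enol ether F1. F1 is purified free of HMPA and of any 1,2-adduct. MeLi in THF at 0 °C then regenerates 10 regiospecifically, and exchange to zinc and addition of acrolein at −78 °C return to the route at 12.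

2. Step 6. The dithiane sulfur may deactivate the ruthenium carbene, and closure to a trisubstituted alkene between two fully substituted carbons may be slower than oligomerisation. The fallback sets out from 13, which with PhI(O2CCF3)2 in methanol gives the sulfur-free dimethyl ketal F2. Metathesis of F2 with the same catalyst gives the bicyclic dimethyl ketal F3. Chemoselective exchange of the ketal with 1,3-propanedithiol and MgBr2·OEt2 in ether (the hindered C1 ketone does not react) returns to the route at 14.

3. Step 11. The hindered ketone may be reduced by β-hydride transfer from the isopropyl reagent, or enolised with loss of silyloxide, or the reagent may attack the benzoate. The fallback sets out from 18 and adds isopropenylmagnesium bromide/CeCl3 at −78 °C, an sp2 nucleophile without a transferable β-hydride, to give the isopropenyl carbinol F4. Diimide (2-nitrobenzenesulfonohydrazide, Et3N, CH2Cl2, rt) then saturates the 1,1-disubstituted alkene without metal catalysis and leaves the trisubstituted ring alkene, returning to the route at 19.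

Further compounds
F1 | step 4 | trimethylsilyl enol ether of the conjugate adduct | CC1=C(O[Si](C)(C)C)C[C@@H](O[Si](C)(C)C(C)(C)C)[C@@H]1C2(CC(C)=C)SCCCS2
F2 | step 6 | dimethyl ketal analogue of 13 (dithiane replaced by C(OMe)2) | C=C[C@H](OC(=O)c3ccccc3)[C@@]1(C)C(=O)C[C@@H](O[Si](C)(C)C(C)(C)C)[C@@H]1C(OC)(OC)CC(C)=C
F3 | step 6 | bicyclic C4 dimethyl ketal analogue of 14 | COC1(OC)CC(C)=C[C@H](OC(=O)c2ccccc2)[C@@]2(C)C(=O)C[C@@H](O[Si](C)(C)C(C)(C)C)[C@H]12
F4 | step 11 | C3 isopropenyl tertiary alcohol, 1-OTIPS | S1CCCSC13CC(C)=C[C@H](OC(=O)c4ccccc4)[C@@]2(C)[C@H](O[Si](C(C)C)(C(C)C)C(C)C)C[C@@](O)(C(C)=C)[C@H]32
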